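## Analysis of the target

Target 24 is a 4-aryl-1-tetralone lignan. The numbering used throughout is: C1 is the carbonyl carbon, C2 and C3 carry the methyl groups, and C4 carries the pendant aryl group. Ring A is the 6,7-dimethoxybenzo ring fused at C4a and C8a, ring B is the cyclohexanone, and ring C is the 3-hydroxy-4-methoxyphenyl group (C1' on C4).

The three contiguous stereocentres are (2S,3R,4R). Ring C and the C3 methyl group are cis, and the two methyl groups are trans.

C2 lies next to the ketone and can be epimerised. With ring C pseudoaxial (turned away from C5–H), the C3 methyl group is equatorial and the required C2 methyl group is equatorial as well. C2 is therefore the thermodynamic epimer and needs no chiral information of its own.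

C3 and C4 cannot be corrected later, and C4 is the hard centre. It is a diarylmethine whose two aryl groups are both 3,4-dioxygenated benzene rings. They are too alike for a reagent to tell apart, and so electron-rich that any C4 cation is planar, p-methoxy-stabilised and without stereochemical memory.

The sensitive parts are the free o-methoxyphenol (oxidants, alkylating agents), the two donor rings (electrophiles, and competition between them in any ring closure), the doubly benzylic C4–H and the enolisable ketone.

The strategy rests on the C3–C4 dyad. With oxygen in place of ring A, this dyad is the pattern left by an anti crotylation of the ring C aldehyde. The benzylic C4–O bond can then be exchanged for the C4–C4a bond by a stereospecific boron-to-carbon shift that inverts C4.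

## Retrosynthetic reasoning

**24 ⇒ 23.** The last bond handled is the O–acyl bond of a ring C phenol ester. The phenol must stay masked through every electrophilic, oxidising and alkylating step. A basic ester exchange at the end adds no separate operation, because the same medium lets C2 settle into its more stable trans arrangement.

**23 ⇒ 21.** The C2–CH3 bond is cut. C2 is the only centre under thermodynamic control, so it can be added to a finished ring without a chiral reagent. The cut leaves a C2 methylene, which traces back to a plain vinyl group. The forward reaction has to mono-methylate enolate 22 on the face away from ring C.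

**21 ⇒ 19.** The C1–C8a bond is cut, which opens ring B. C8a lies para to the C6 methoxy group and is the natural site for acylation of ring A. Closing the ring at C4–C4a instead would need a C4 cation and would lose the stereocentre. The forward acylation must choose ring A over ring C. Both ring C positions ortho to C4 are meta to its methoxy group and are helped only by the C3' oxygen, which the acyl group of 19 mutes.

**19 ⇒ 17 ⇒ 15 ⇒ 14.** No skeletal bond is cut here. C2 and C1 are recognised as the two carbons of a terminal vinyl group. A vinyl group survives organolithium and boronate chemistry, which a carboxyl derivative would not. The forward steps are protecting-group exchange on the phenol, anti-Markovnikov hydration and oxidation.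

**14 ⇒ 12.** The C4–H bond is traced back to a C4–B bond. A tertiary, doubly benzylic boronic ester gives up boron for hydrogen with retention under a hydrated fluoride source. The same reagent removes the silyl ether of ring C, so two tasks are done in one step.

**12 ⇒ 8 + 9.** The C4–C4a bond is cut; this is the key disconnection. Ring A is delivered from the boron of 9 to a carbon that still carries the carbamate oxygen of 8. Cutting here lets the two similar aryl groups arrive at different times and by different mechanisms, so they never have to be distinguished. The forward reaction has to pass the carbinol configuration on to a quaternary carbon without leakage.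

**8 ⇒ 5 ⇒ 2 + 3 (with 6).** The C3–C4 bond is cut. A single catalytic, enantioselective anti crotylation of 2 with 3 sets C3 for good and sets C4 in latent form. Carbamoylation with 6 turns the hydroxyl group into a directing group for lithiation and also into a leaving group.

**2 ⇒ 1.** The silyl ether is removed in the retrosynthetic sense, which leads to commercial 1.

## Alternatives that were turned down

**Alternative 1:** Ring B is cut at C1–C2 and C3–C4 together. This leads to the o-benzylbenzaldehyde A1 as a masked diene and furan-2(5H)-one A2 as the two-carbon partner.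
- *Forward key step.* A1 is irradiated near 365 nm with Ti(Oi-Pr)4 A3 and a TADDOL-type diol. Hydrogen transfer from the diarylmethane carbon to the excited formyl group gives the E hydroxy-o-quinodimethane. Held on titanium, it adds A2 endo to give the all-cis hydroxy lactone A4.
- *For it.* One operation closes ring B, forms two C–C bonds and fixes C1 to C4. In bonds and stereocentres per step it is clearly stronger than the chosen route, which needs separate steps for the ring.
- *Against it.* The substituents at C2 and C3 arrive as a lactone carbonyl and an OCH2 group, and both must be taken down to methyl.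
  - That means lactone reduction, double activation of a 1,4-diol that readily closes to a cyclic ether, and double hydride displacement. All of this happens beside a benzylic C1 alcohol that eliminates easily.
  - C1 oxidation, inversion of C2 by epimerisation and debenzylation still follow. About seven repair steps are added to the three or four needed for A1.
  - C4 also depends on the geometry of an aryl-terminated photoenol and on the endo preference of a weak dienophile. The substrate secures neither.
- *Comparison.* In the chosen route the C3 methyl group arrives as a methyl group, C4 is written by stereospecific events only, and no carbon has to be deoxygenated.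

**Alternative 2:** Only the C4–ring C bond is cut, and the C3 methyl group is replaced by a quinolin-8-yl carboxamide. This gives the C4-unsubstituted tetralone amide A5 and the aryl iodide A6.
- *Forward key step.* With Pd(OAc)2 A7 and AgOAc A8, the bidentate amide binds divalent palladium and one C4 methylene hydrogen is cleaved through a five-membered palladacycle. Oxidative addition of A6 and reductive elimination give A9, with the new aryl group on the face of the amide.
- *For it.* The cis relation follows from the geometry of the metallacycle, and ring C enters late. In modularity this plan is stronger.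
- *Against it.*
  - A5 must already be a single enantiomer with C2 and C3 in place, so the asymmetric problem is only moved upstream.
  - The hot acetate medium threatens C2 (α to the ketone) and C3 (α to the amide).
  - A tetralone under divalent palladium and a silver oxidant is prone to dehydrogenation to a naphthol, which would erase all three centres.
  - After coupling, the amide carbon has to go down to methyl beside a ketone. This takes auxiliary removal, reduction, activation and deoxygenation, with ketone protection, or four to six steps.
- *Comparison.* The chosen route gives up late-stage variation of ring C. In return it obtains both fixed stereocentres from one catalytic step and needs no directing group.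

**Alternative 3:** The C3–CH3 bond is cut, which leads to the γ,γ-diaryl (E)-unsaturated thioester A10.
- *Forward key step.* MeMgBr A11 adds to the β-carbon under CuBr·SMe2 A12 and a JosiPhos-type ferrocenyl bisphosphine to give A13.
- *For it.* The reaction type is dependable for linear unsaturated thioesters. The thioester is a good acyl donor for an anionic ring closure. The bromine on ring A fixes the site of that closure beyond doubt, which is stronger than the electronic differentiation the chosen route uses in its acylation.
- *Against it.*
  - C4 must exist as a single enantiomer before the key step, and the plan offers no way to make it, so the hardest centre is left unsolved.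
  - The C4–H of A10 is doubly benzylic, allylic and vinylogous to the thioester. Deprotonation by the Grignard reagent, with racemisation or deconjugation, competes with addition.
  - The catalyst has to overrule a bulky γ-substituent, which raises matched and mismatched pairing.
- *Comparison.* After the key step the two plans are of similar length. The chosen route addresses C4 directly and derives C3 and C4 from the same transition state. It borrows the halogen-directed closure only as a reserve.

Key step: step 4

Assumption: the facial sense of the phosphoric acid catalyst is taken from its usual behaviour with aromatic aldehydes, where the R acid delivers the allyl unit to the Re face and gives R carbinols. The S acid is therefore specified for the (1S,2S) alcohol. If aldehyde 2 behaved otherwise, the antipodal acid would be used and nothing else would change.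

## Route

Step 1
Reactants: 1 3-hydroxy-4-methoxybenzaldehyde (isovanillin)
Product: 2 4-methoxy-3-(triisopropylsilyloxy)benzaldehyde
Conditions: TIPSCl, imidazole, DMF, 0 °C → rt
Reagents that add atoms: triisopropylsilyl chloride, CC(C)[Si](Cl)(C(C)C)C(C)C
Why: Silyl ether formation at the only hydroxyl group. The bulky silyl ether withstands sec-butyllithium, shields the neighbouring ring C positions from metalation and is removed by the fluoride of step 5 without a separate step.

Step 2
Reactants: 2 4-methoxy-3-(triisopropylsilyloxy)benzaldehyde; 3 (E)-crotylboronic acid pinacol ester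
Product: 5 (1S,2S)-1-[4-methoxy-3-(triisopropylsilyloxy)phenyl]-2-methylbut-3-en-1-ol, via pinacol borate 4 (not isolated)
Conditions: (S)-TRIP [(S)-3,3'-bis(2,4,6-triisopropylphenyl)-1,1'-binaphthyl-2,2'-diyl hydrogen phosphate] (5 mol %), 4 Å MS, toluene, −30 °C; aq. NaHCO3
Reagents that add atoms: none
Why: Brønsted acid catalysed allylboration through a closed chair (Zimmerman–Traxler) transition state, in which the E geometry of 3 places the methyl group equatorial and gives the anti C3/C4 relationship. The chiral phosphate, hydrogen-bonded to a boronate oxygen and to the formyl hydrogen, should open the Si face of 2 and so set (1S,2S). Borate 4 is hydrolysed on work-up.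

Step 3
Reactants: 5 (1S,2S)-1-[4-methoxy-3-(triisopropylsilyloxy)phenyl]-2-methylbut-3-en-1-ol; 6 N,N-diisopropylcarbamoyl chloride
Product: 8 (1S,2S)-1-[4-methoxy-3-(triisopropylsilyloxy)phenyl]-2-methylbut-3-en-1-yl N,N-diisopropylcarbamate, via sodium alkoxide 7 (not isolated)
Conditions: NaH, THF, 0 °C; 6, 0 → 45 °C
Reagents that add atoms: sodium hydride, [H-].[Na+] (its sodium stays only in 7)
Why: O-Carbamoylation of alkoxide 7, in which no bond to a stereocentre is touched. Working through the alkoxide at mild temperature avoids the ionisation that a p-methoxybenzylic ester risks when heated with amine hydrochlorides, and the bulk of both partners keeps silyl transfer slow.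

Step 4
Reactants: 8 (1S,2S)-1-[4-methoxy-3-(triisopropylsilyloxy)phenyl]-2-methylbut-3-en-1-yl N,N-diisopropylcarbamate; 9 2-(3,4-dimethoxyphenyl)-4,4,5,5-tetramethyl-1,3,2-dioxaborolane
Product: 12 2-{(1S,2S)-1-(3,4-dimethoxyphenyl)-1-[4-methoxy-3-(triisopropylsilyloxy)phenyl]-2-methylbut-3-en-1-yl}-4,4,5,5-tetramethyl-1,3,2-dioxaborolane, via lithiated carbamate 10 (not isolated), via lithium boronate complex 11 (not isolated)
Conditions: s-BuLi, TMEDA, Et2O, −78 °C; 9, −78 °C; MgBr2 in MeOH, −78 °C → rt
Reagents that add atoms: sec-butyllithium, [Li]C(C)CC (its lithium stays only in 10 and 11)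
Why: s-BuLi/TMEDA, held by the carbamate carbonyl, removes the benzylic hydrogen of 8 with retention and gives the tertiary α-oxybenzyllithium 10, which keeps its configuration at −78 °C. Boronate 9 is taken up on the lithium-bearing face (retention, because a boronate oxygen binds lithium) to give complex 11. On warming, the 3,4-dimethoxyphenyl group moves from boron to carbon antiperiplanar to the leaving carbamate, so the C4–C4a bond forms with inversion at C4. MgBr2 activates the carbamate and speeds the shift, while MeOH protonates any 10 released by reversal of the borylation, so racemised material cannot re-enter. The closest known reaction type is lithiation–borylation of enantioenriched secondary benzylic carbamates, homoallylic ones included, with aryl pinacol boronates. No ring is closed. The one new stereocentre, quaternary C4, is controlled only by the carbinol configuration of 8 through the retention–retention–inversion sequence, and C3 is a spectator. The step needs site-selective deprotonation (benzylic C–H against the allylic C3–H and the ring C positions), secured by the proximity effect of the carbamate and the bulk of the silyl ether, and migration of aryl rather than of a pinacol oxygen, secured by the high migratory aptitude of the donor-substituted ring A.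

Step 5
Reactants: 12 2-{(1S,2S)-1-(3,4-dimethoxyphenyl)-1-[4-methoxy-3-(triisopropylsilyloxy)phenyl]-2-methylbut-3-en-1-yl}-4,4,5,5-tetramethyl-1,3,2-dioxaborolane
Product: 14 5-[(1R,2S)-1-(3,4-dimethoxyphenyl)-2-methylbut-3-en-1-yl]-2-methoxyphenol, via desilylated boronic ester 13 (not isolated)
Conditions: Bu4NF·3H2O (excess), toluene, rt → 45 °C; aq. NH4Cl
Reagents that add atoms: none
Why: Fluoride first cleaves the aryl silyl ether (13) and then adds to boron, and the doubly benzylic carbon is protonated by hydrogen-bonded water on the face that boron leaves (stereoretentive protodeboronation of tertiary benzylic boronic esters). C4 should therefore end as the diarylmethine with ring A where the carbamate oxygen stood, inverted, which is the 3,4-cis series. The donor rings keep free carbanion character, and with it racemisation, low.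

Step 6
Reactants: 14 5-[(1R,2S)-1-(3,4-dimethoxyphenyl)-2-methylbut-3-en-1-yl]-2-methoxyphenol
Product: 15 5-[(1S,2S)-1-(3,4-dimethoxyphenyl)-2-methylbut-3-en-1-yl]-2-methoxyphenyl pivalate
Conditions: PivCl, Et3N, DMAP (cat.), CH2Cl2, 0 °C → rt
Reagents that add atoms: pivaloyl chloride, CC(C)(C)C(=O)Cl
Why: Acylation of the phenol; only the descriptor at C4 changes, not the geometry. The pivalate turns the C3' oxygen into a weak donor for step 9, and its bulk lets it survive hydroboration, acid and a hindered amide base.

Step 7
Reactants: 15 5-[(1S,2S)-1-(3,4-dimethoxyphenyl)-2-methylbut-3-en-1-yl]-2-methoxyphenyl pivalate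
Product: 17 5-[(1S,2S)-1-(3,4-dimethoxyphenyl)-4-hydroxy-2-methylbutyl]-2-methoxyphenyl pivalate, via B-alkyl-9-BBN adduct 16 (not isolated)
Conditions: 9-BBN, THF, 0 °C → rt; NaBO3·4H2O, THF–H2O, rt
Reagents that add atoms: 9-borabicyclo[3.3.1]nonane, B1C2CCCC1CCC2 (held only in 16); sodium perborate, [Na+].[O-]OB=O
Why: Hydroboration–oxidation, in which 9-BBN places boron on the terminal carbon of the monosubstituted alkene for steric reasons and leaves the ester alone. Perborate is chosen as the mild oxidant because alkaline hydrogen peroxide would perhydrolyse an aryl ester.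

Step 8
Reactants: 17 5-[(1S,2S)-1-(3,4-dimethoxyphenyl)-4-hydroxy-2-methylbutyl]-2-methoxyphenyl pivalate
Product: 19 (3S,4S)-4-(3,4-dimethoxyphenyl)-4-[4-methoxy-3-(pivaloyloxy)phenyl]-3-methylbutanoic acid, via aldehyde 18 (not isolated)
Conditions: TEMPO (cat.), PhI(OAc)2, MeCN–H2O, rt
Reagents that add atoms: water, O
Why: Oxoammonium-mediated oxidation of a primary alcohol through aldehyde 18 and its hydrate to the acid. The system contains no chlorine, so ring A is not halogenated, and it is not basic, so the pivalate stays in place.

Step 9
Reactants: 19 (3S,4S)-4-(3,4-dimethoxyphenyl)-4-[4-methoxy-3-(pivaloyloxy)phenyl]-3-methylbutanoic acid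
Product: 21 (3S,4R)-6,7-dimethoxy-4-[4-methoxy-3-(pivaloyloxy)phenyl]-3-methyl-3,4-dihydronaphthalen-1(2H)-one, via mixed trifluoroacetic anhydride 20 (not isolated)
Conditions: (CF3CO)2O, CF3CO2H–CH2Cl2, 0 °C → rt
Reagents that add atoms: trifluoroacetic anhydride, O=C(OC(=O)C(F)(F)F)C(F)(F)F (its acyl group stays only in 20)
Why: Intramolecular Friedel–Crafts acylation through 20 forms C1–C8a and closes the six-membered ring B. Ring A reacts para to a methoxy group, whereas both candidate positions of ring C are meta to its methoxy group and are served only by the acylated oxygen, so ring A should win. No stereocentre takes part, and the mild acid spares the methyl ethers.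

Step 10
Reactants: 21 (3S,4R)-6,7-dimethoxy-4-[4-methoxy-3-(pivaloyloxy)phenyl]-3-methyl-3,4-dihydronaphthalen-1(2H)-one
Product: 23 (2S,3R,4R)-6,7-dimethoxy-4-[4-methoxy-3-(pivaloyloxy)phenyl]-2,3-dimethyl-3,4-dihydronaphthalen-1(2H)-one, via lithium enolate 22 (not isolated)
Conditions: LiN(SiMe3)2 (1.05 equiv), THF, −78 °C; MeI, −78 → −40 °C
Reagents that add atoms: lithium hexamethyldisilazide, [Li]N([Si](C)(C)C)[Si](C)(C)C (its lithium stays only in 22); iodomethane, CI
Why: Kinetic enolate alkylation. In 22 the pseudoaxial ring C covers one face, so MeI should reach C2 from the face opposite ring C and the C3 methyl group, which gives the 2,3-trans (2S) centre. The hindered silylamide at low temperature leaves the hindered aryl ester alone.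

Step 11
Reactants: 23 (2S,3R,4R)-6,7-dimethoxy-4-[4-methoxy-3-(pivaloyloxy)phenyl]-2,3-dimethyl-3,4-dihydronaphthalen-1(2H)-one
Product: 24 (2S,3R,4R)-4-(3-hydroxy-4-methoxyphenyl)-6,7-dimethoxy-2,3-dimethyl-3,4-dihydronaphthalen-1(2H)-one
Conditions: K2CO3, MeOH, argon, rt; aq. NH4Cl
Reagents that add atoms: none
Why: Base-catalysed transesterification frees the phenol. In the same medium C2 equilibrates through the enolate, and the arrangement with ring C pseudoaxial and both methyl groups equatorial is that of the target, so any 2,3-cis material from step 10 should converge on 24. C3 and C4 are not acidic under these conditions.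

## Compound list

1 | 3-hydroxy-4-methoxybenzaldehyde (isovanillin) | COc1ccc(C=O)cc1O | starting material
2 | 4-methoxy-3-(triisopropylsilyloxy)benzaldehyde | COc1ccc(C=O)cc1O[Si](C(C)C)(C(C)C)C(C)C | intermediate
3 | (E)-crotylboronic acid pinacol ester | C/C=C/CB1OC(C)(C)C(C)(C)O1 | starting material
4 | 2-{(1S,2S)-1-[4-methoxy-3-(triisopropylsilyloxy)phenyl]-2-methylbut-3-en-1-yloxy}-4,4,5,5-tetramethyl-1,3,2-dioxaborolane (pinacol borate of 5) | COc1ccc([C@H]([C@@H](C)C=C)OB2OC(C)(C)C(C)(C)O2)cc1O[Si](C(C)C)(C(C)C)C(C)C | intermediate
5 | (1S,2S)-1-[4-methoxy-3-(triisopropylsilyloxy)phenyl]-2-methylbut-3-en-1-ol (anti) | COc1ccc([C@H]([C@@H](C)C=C)O)cc1O[Si](C(C)C)(C(C)C)C(C)C | intermediate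
6 | N,N-diisopropylcarbamoyl chloride | CC(C)N(C(C)C)C(Cl)=O | starting material
7 | sodium (1S,2S)-1-[4-methoxy-3-(triisopropylsilyloxy)phenyl]-2-methylbut-3-en-1-olate | COc1ccc([C@H]([C@@H](C)C=C)[O-])cc1O[Si](C(C)C)(C(C)C)C(C)C.[Na+] | intermediate
8 | (1S,2S)-1-[4-methoxy-3-(triisopropylsilyloxy)phenyl]-2-methylbut-3-en-1-yl N,N-diisopropylcarbamate | COc1ccc([C@H]([C@@H](C)C=C)OC(=O)N(C(C)C)C(C)C)cc1O[Si](C(C)C)(C(C)C)C(C)C | intermediate
9 | 2-(3,4-dimethoxyphenyl)-4,4,5,5-tetramethyl-1,3,2-dioxaborolane | COc1ccc(B2OC(C)(C)C(C)(C)O2)cc1OC | starting material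
10 | α-lithiated 8 (lithium in the place of the benzylic hydrogen, configuration retained) | COc1ccc([C@]([Li])([C@@H](C)C=C)OC(=O)N(C(C)C)C(C)C)cc1O[Si](C(C)C)(C(C)C)C(C)C | intermediate
11 | lithium boronate complex of 10 and 9 (boron in the place of lithium, configuration retained) | COc1ccc([C@]([B-]2(c3ccc(OC)c(OC)c3)OC(C)(C)C(C)(C)O2)([C@@H](C)C=C)OC(=O)N(C(C)C)C(C)C)cc1O[Si](C(C)C)(C(C)C)C(C)C.[Li+] | intermediate
12 | 2-{(1S,2S)-1-(3,4-dimethoxyphenyl)-1-[4-methoxy-3-(triisopropylsilyloxy)phenyl]-2-methylbut-3-en-1-yl}-4,4,5,5-tetramethyl-1,3,2-dioxaborolane | COc1ccc([C@@](B2OC(C)(C)C(C)(C)O2)([C@@H](C)C=C)c2ccc(OC)c(OC)c2)cc1O[Si](C(C)C)(C(C)C)C(C)C | intermediate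
13 | 5-[(1R,2S)-1-(3,4-dimethoxyphenyl)-2-methyl-1-(4,4,5,5-tetramethyl-1,3,2-dioxaborolan-2-yl)but-3-en-1-yl]-2-methoxyphenol | COc1ccc([C@@](B2OC(C)(C)C(C)(C)O2)([C@@H](C)C=C)c2ccc(OC)c(OC)c2)cc1O | intermediate
14 | 5-[(1R,2S)-1-(3,4-dimethoxyphenyl)-2-methylbut-3-en-1-yl]-2-methoxyphenol | COc1ccc([C@@H]([C@@H](C)C=C)c2ccc(OC)c(OC)c2)cc1O | intermediate
15 | 5-[(1S,2S)-1-(3,4-dimethoxyphenyl)-2-methylbut-3-en-1-yl]-2-methoxyphenyl pivalate | COc1ccc([C@@H]([C@@H](C)C=C)c2ccc(OC)c(OC)c2)cc1OC(=O)C(C)(C)C | intermediate
16 | 5-[(1S,2S)-4-(9-borabicyclo[3.3.1]nonan-9-yl)-1-(3,4-dimethoxyphenyl)-2-methylbutyl]-2-methoxyphenyl pivalate | COc1ccc([C@@H]([C@@H](C)CCB2C3CCCC2CCC3)c2ccc(OC)c(OC)c2)cc1OC(=O)C(C)(C)C | intermediate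
17 | 5-[(1S,2S)-1-(3,4-dimethoxyphenyl)-4-hydroxy-2-methylbutyl]-2-methoxyphenyl pivalate | COc1ccc([C@@H]([C@@H](C)CCO)c2ccc(OC)c(OC)c2)cc1OC(=O)C(C)(C)C | intermediate
18 | 5-[(1S,2S)-1-(3,4-dimethoxyphenyl)-2-methyl-4-oxobutyl]-2-methoxyphenyl pivalate | COc1ccc([C@@H]([C@@H](C)CC=O)c2ccc(OC)c(OC)c2)cc1OC(=O)C(C)(C)C | intermediate
19 | (3S,4S)-4-(3,4-dimethoxyphenyl)-4-[4-methoxy-3-(pivaloyloxy)phenyl]-3-methylbutanoic acid | COc1ccc([C@@H]([C@@H](C)CC(=O)O)c2ccc(OC)c(OC)c2)cc1OC(=O)C(C)(C)C | intermediate
20 | (3S,4S)-4-(3,4-dimethoxyphenyl)-4-[4-methoxy-3-(pivaloyloxy)phenyl]-3-methylbutanoic trifluoroacetic anhydride | COc1ccc([C@@H]([C@@H](C)CC(=O)OC(=O)C(F)(F)F)c2ccc(OC)c(OC)c2)cc1OC(=O)C(C)(C)C | intermediate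
21 | (3S,4R)-6,7-dimethoxy-4-[4-methoxy-3-(pivaloyloxy)phenyl]-3-methyl-3,4-dihydronaphthalen-1(2H)-one (aryl and methyl cis) | COc1ccc([C@@H]2c3cc(OC)c(OC)cc3C(=O)C[C@@H]2C)cc1OC(=O)C(C)(C)C | intermediate
22 | lithium enolate of 21 (C1–OLi, C1=C2; C3 and C4 as in 21) | COc1ccc([C@@H]2c3cc(OC)c(OC)cc3C(O[Li])=C[C@@H]2C)cc1OC(=O)C(C)(C)C | intermediate
23 | (2S,3R,4R)-6,7-dimethoxy-4-[4-methoxy-3-(pivaloyloxy)phenyl]-2,3-dimethyl-3,4-dihydronaphthalen-1(2H)-one | COc1ccc([C@@H]2c3cc(OC)c(OC)cc3C(=O)[C@@H](C)[C@@H]2C)cc1OC(=O)C(C)(C)C | intermediate
24 | (2S,3R,4R)-4-(3-hydroxy-4-methoxyphenyl)-6,7-dimethoxy-2,3-dimethyl-3,4-dihydronaphthalen-1(2H)-one (CNP0170223.1) | COc1ccc([C@@H]2c3cc(OC)c(OC)cc3C(=O)[C@@H](C)[C@@H]2C)cc1O | target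

## Step count and least certain steps

Total: 11 steps. Longest linear sequence: 11 steps (1 → 24). Compounds 3, 6 and 9 are bought and enter directly.

**Step 4 (key step).**
- *What may go wrong.* The deprotonation may be slow, because the benzylic position is flanked by a branched carbon and sits on a donor-substituted ring. The borylation may be reversible, because both partners are crowded. On warming, the boronate complex could then fall apart, and the freed organolithium could lose its configuration or undergo an oxygen-to-carbon carbamoyl shift. Metalation of ring C is a lesser risk.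
- *Fallback.* It sets out from 8 and 9 and comes back at 14. It keeps the same bond and the same partners but replaces the 1,2-shift by a stereospecific nickel-catalysed Suzuki–Miyaura-type coupling of the benzylic carbamate (Ni(cod)2, 1,3-dimesitylimidazolin-2-ylidene, KOt-Bu, n-BuOH, THF). With this carbene ligand, zerovalent nickel is known to open the benzylic C–O bond with inversion, and the later steps retain. The coupling would therefore give directly the silyl-protected diarylmethine {5-[(1S,2S)-1-(3,4-dimethoxyphenyl)-2-methylbut-3-en-1-yl]-2-methoxyphenoxy}triisopropylsilane F1. Bu4NF in THF then gives 14, so steps 4 and 5 are both bypassed.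
- *Weak points of the fallback.* Oxidative addition is harder for a simple benzene ring than for extended arenes, and β-hydride loss toward C3 is possible.

**Step 5.**
- *What may go wrong.* The most likely failure is a sluggish C–B protonolysis. The early desilylation leaves a phenoxide, which makes an already electron-rich benzylic carbon even less willing to take up negative charge. Forcing the reaction invites partial loss of configuration at C4.
- *Fallback.* It sets out from 12 and comes back at 15. It changes the substrate on which boron is exchanged. Buffered fluoride (Bu4NF/AcOH, THF, 0 °C) removes only the silyl group, and 13 is isolated. Pivaloylation (PivCl, Et3N, DMAP) gives 5-[(1S,2S)-1-(3,4-dimethoxyphenyl)-2-methyl-1-(4,4,5,5-tetramethyl-1,3,2-dioxaborolan-2-yl)but-3-en-1-yl]-2-methoxyphenyl pivalate F2. Its acceptor-modified ring C should ease the protodeboronation with CsF and a slight excess of water in 1,4-dioxane, the variant established for diarylalkyl boronic esters.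

**Step 10.**
- *What may go wrong.* Proton exchange between enolate and product may lead to double methylation. The enolate or the amide base may attack the aryl ester, and the phenoxide so released would then be O-methylated. Facial selectivity is a minor concern, since step 11 corrects it.
- *Fallback.* It sets out from 21 and comes back at 24. It avoids strong base and cannot add more than one carbon.
  - Soft enolisation (TMSOTf, Et3N, CH2Cl2, 0 °C) gives the trimethylsilyl enol ether of 21 F5.
  - Simmons–Smith cyclopropanation (Et2Zn, CH2I2, CH2Cl2) on the face away from ring C gives the siloxycyclopropane F6.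
  - K2CO3 in MeOH then removes the silyl group, opens the cyclopropanol at the C1–CH2 bond to the C2 methyl ketone, cleaves the pivalate and equilibrates C2 in one operation.

**Step 9.**
- *What may go wrong.* Acylation may compete at ring C para to the acyloxy group, or at the crowded ring A position between C4a and the methoxy group. Intermolecular acylation is possible if the ring closure is slow.
- *Fallback.* It sets out from 19 and comes back at 21. It fixes the site with a halogen instead of relying on electronics.
  - Iodination (NIS, cat. CF3CO2H, MeCN) takes place on the more activated ring A, para to a methoxy group. It gives (3S,4R)-4-(2-iodo-4,5-dimethoxyphenyl)-4-[4-methoxy-3-(pivaloyloxy)phenyl]-3-methylbutanoic acid F3.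
  - Coupling with MeNHOMe·HCl (EDC, i-Pr2NEt) gives the Weinreb amide F4.
  - Iodine–magnesium exchange with i-PrMgCl·LiCl (THF, −20 → 0 °C), which tolerates the pivalate, triggers a Parham-type cyclisation onto the amide.

**Step 7.**
- *What may go wrong.* The aryl pivalate may be partly cleaved by the peroxide nucleophile during oxidation of the borane. The phenol would then be exposed to step 8.
- *Fallback.* It sets out from 15 and comes back at 19. It avoids boron and peroxide altogether. An aldehyde-selective, nitrite-modified Wacker oxidation (PdCl2(PhCN)2, CuCl2·2H2O, AgNO2, t-BuOH–MeNO2, O2) gives aldehyde 18, which is now isolated. The allylic branching should reinforce its anti-Markovnikov sense. A Pinnick oxidation (NaClO2, NaH2PO4, 2-methyl-2-butene) then gives 19. This fallback makes no compound outside the compound list (F0).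

## Further compounds

F1 | step 4 | {5-[(1S,2S)-1-(3,4-dimethoxyphenyl)-2-methylbut-3-en-1-yl]-2-methoxyphenoxy}triisopropylsilane | COc1ccc([C@@H]([C@@H](C)C=C)c2ccc(OC)c(OC)c2)cc1O[Si](C(C)C)(C(C)C)C(C)C
F2 | step 5 | 5-[(1S,2S)-1-(3,4-dimethoxyphenyl)-2-methyl-1-(4,4,5,5-tetramethyl-1,3,2-dioxaborolan-2-yl)but-3-en-1-yl]-2-methoxyphenyl pivalate | COc1ccc([C@@](B2OC(C)(C)C(C)(C)O2)([C@@H](C)C=C)c2ccc(OC)c(OC)c2)cc1OC(=O)C(C)(C)C
F0 | step 7 | none | none
F3 | step 9 | (3S,4R)-4-(2-iodo-4,5-dimethoxyphenyl)-4-[4-methoxy-3-(pivaloyloxy)phenyl]-3-methylbutanoic acid | COc1ccc([C@@H]([C@@H](C)CC(=O)O)c2cc(OC)c(OC)cc2I)cc1OC(=O)C(C)(C)C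
F4 | step 9 | (3S,4R)-4-(2-iodo-4,5-dimethoxyphenyl)-N-methoxy-4-[4-methoxy-3-(pivaloyloxy)phenyl]-N,3-dimethylbutanamide (Weinreb amide) | COc1ccc([C@@H]([C@@H](C)CC(=O)N(C)OC)c2cc(OC)c(OC)cc2I)cc1OC(=O)C(C)(C)C
F5 | step 10 | trimethylsilyl enol ether of 21 (C1–OSiMe3, C1=C2; C3 and C4 as in 21) | COc1ccc([C@@H]2c3cc(OC)c(OC)cc3C(O[Si](C)(C)C)=C[C@@H]2C)cc1OC(=O)C(C)(C)C
F6 | step 10 | siloxycyclopropane from F5 (methylene bridge across C1–C2 on the face opposite ring C; C3 and C4 as in 21) | COc1ccc([C@@H]2c3cc(OC)c(OC)cc3[C@@]3(O[Si](C)(C)C)C[C@H]3[C@@H]2C)cc1OC(=O)C(C)(C)C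
A1 | alternative 1 | 2-[3-(benzyloxy)-4-methoxybenzyl]-4,5-dimethoxybenzaldehyde | COc1ccc(Cc2cc(OC)c(OC)cc2C=O)cc1OCc1ccccc1
A2 | alternative 1 | furan-2(5H)-one | O=C1OCC=C1
A3 | alternative 1 | titanium tetraisopropoxide, Ti(Oi-Pr)4 | CC(C)[O-].CC(C)[O-].CC(C)[O-].CC(C)[O-].[Ti+4]
A4 | alternative 1 | all-cis 4-[3-(benzyloxy)-4-methoxyphenyl]-9-hydroxy-6,7-dimethoxy-3a,4,9,9a-tetrahydronaphtho[2,3-c]furan-1(3H)-one | COc1ccc([C@@H]2c3cc(OC)c(OC)cc3[C@H](O)[C@@H]3C(=O)OC[C@H]23)cc1OCc1ccccc1
A5 | alternative 2 | 6,7-dimethoxy-3-methyl-4-oxo-N-(quinolin-8-yl)-1,2,3,4-tetrahydronaphthalene-2-carboxamide (methyl trans to the amide, as drawn) | C1c2cc(OC)c(OC)cc2C(=O)[C@@H](C)[C@@H]1C(=O)Nc1cccc2cccnc12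
A6 | alternative 2 | 2-(benzyloxy)-4-iodo-1-methoxybenzene | COc1ccc(I)cc1OCc1ccccc1
A7 | alternative 2 | palladium diacetate, Pd(OAc)2 | CC(=O)[O-].CC(=O)[O-].[Pd+2]
A8 | alternative 2 | silver acetate, AgOAc | CC(=O)[O-].[Ag+]
A9 | alternative 2 | 1-[3-(benzyloxy)-4-methoxyphenyl]-6,7-dimethoxy-3-methyl-4-oxo-N-(quinolin-8-yl)-1,2,3,4-tetrahydronaphthalene-2-carboxamide (aryl cis to the amide, as drawn) | COc1ccc([C@@H]2c3cc(OC)c(OC)cc3C(=O)[C@@H](C)[C@@H]2C(=O)Nc2cccc3cccnc23)cc1OCc1ccccc1
A10 | alternative 3 | S-ethyl (E)-4-[3-(benzyloxy)-4-methoxyphenyl]-4-(2-bromo-4,5-dimethoxyphenyl)but-2-enethioate (C4 as drawn) | CCSC(=O)/C=C/[C@H](c1ccc(OC)c(OCc2ccccc2)c1)c1cc(OC)c(OC)cc1Br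
A11 | alternative 3 | methylmagnesium bromide, MeMgBr | C[Mg]Br
A12 | alternative 3 | copper bromide dimethyl sulfide complex, CuBr·SMe2 | CSC.Br[Cu]
A13 | alternative 3 | S-ethyl 4-[3-(benzyloxy)-4-methoxyphenyl]-4-(2-bromo-4,5-dimethoxyphenyl)-3-methylbutanethioate (configuration as drawn) | CCSC(=O)C[C@H](C)[C@H](c1ccc(OC)c(OCc2ccccc2)c1)c1cc(OC)c(OC)cc1Br
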